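**Plan**

- Cuts: (a) the ketone C–C bond between pyridone C3 and the acyl carbon (3-lithiopyridine + decalin aldehyde, then oxidation); (b) the pyridone C5–C1' bond (5-lithiopyridine + quinone monoketal); (c) the two C–O bonds of the oxirane at C2' and C3'; (d) decalin bonds C1–C2 and C4a–C8a (intramolecular Diels–Alder reaction).
- Enabling feature: C1' (the quaternary carbinol on pyridone C5) is tied to C4' by two three-carbon arms, C2'–C3' carrying the oxirane and C6'–C5' as methylenes. C1', C2' and C3' can therefore be drawn from a mirror-symmetric 4-pyridyl-4-silyloxycyclohexa-2,5-dienone in which C1' is prochiral.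
- Forward order: pyridine–dienone union, desymmetrising epoxidation (oxirane ring), saturation and reduction of the second arm; separately the decalin (both carbocycles in one cycloaddition); then fragment union, oxidation, fluoride unmasking.
- Stereochemistry: C1', C2', C3' from the catalytic epoxidation (substrate picks the face, catalyst picks the arm); C4' from substrate-controlled hydride delivery; decalin C7 from (S)-citronellal, relayed to C1, C4a, C8a in the endo cycloaddition; C2 by equilibration of the aldehyde; E-alkenes from Wittig and Julia–Kocienski reactions.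

Key step: step 4

Remark on locants: C1'–C6' are the carbons of the cyclohexane ring on pyridone C5 (C1' quaternary, C2'/C3' oxirane, C4' secondary carbinol); decalin locants follow octahydronaphthalene numbering (C1 propenyl, C2 acyl).

Assumption: the quinidine-derived primary amine is taken to select the arm that leads to the (1R,5R,6S) epoxy enone, by analogy with its sense on simple cyclohexenones. If the dienone responds with the opposite sense, the quinine-derived pseudoenantiomer is used and nothing else changes.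

**Route**

Step 1
Reactants: 1 5-bromo-2,4-dichloropyridine
Product: 2 5-bromo-2,4-bis[2-(trimethylsilyl)ethoxy]pyridine
Conditions: Me3SiCH2CH2OH (2.4 equiv), NaH (2.6 equiv), THF/DMF, 0 → 70 °C
Reagents that add atoms: 2-(trimethylsilyl)ethanol, C[Si](C)(C)CCO
Why: Two nucleophilic aromatic substitutions (addition–elimination) replace the chlorides at C4 and C2, which the ring nitrogen activates, while the C5 bromide is not activated; the 2-(trimethylsilyl)ethyl ethers are chosen so that the pyridone can be released at the end by fluoride in the presence of the oxirane.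

Step 2
Reactants: 2 5-bromo-2,4-bis[2-(trimethylsilyl)ethoxy]pyridine, 3 4,4-dimethoxycyclohexa-2,5-dien-1-one
Product: 6 5-[4,4-dimethoxy-1-(triethylsilyloxy)cyclohexa-2,5-dien-1-yl]-2,4-bis[2-(trimethylsilyl)ethoxy]pyridine, via aryllithium 4 (not isolated), via lithium alkoxide 5 (not isolated)
Conditions: n-BuLi, THF, −78 °C; then 3, −78 °C; then Et3SiCl, DMAP (cat.), −78 °C → rt
Reagents that add atoms: chlorotriethylsilane, CC[Si](Cl)(CC)CC
Why: Bromine–lithium exchange outruns ring deprotonation at −78 °C, the hard aryllithium adds 1,2 to the only carbonyl of the quinone monoketal, and the tertiary lithium alkoxide is silylated in the same flask so that no free hydroxyl can later direct the peroxide.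

Step 3
Reactants: 6 5-[4,4-dimethoxy-1-(triethylsilyloxy)cyclohexa-2,5-dien-1-yl]-2,4-bis[2-(trimethylsilyl)ethoxy]pyridine
Product: 7 4-{4,6-bis[2-(trimethylsilyl)ethoxy]pyridin-3-yl}-4-(triethylsilyloxy)cyclohexa-2,5-dien-1-one
Conditions: 5% aq. oxalic acid, THF, 0 °C → rt
Reagents that add atoms: water, O
Why: Acid-catalysed hydrolysis of the doubly allylic dimethyl ketal through its delocalised oxocarbenium ion is much faster than cleavage of the hindered tertiary triethylsilyl ether and gives the achiral cross-conjugated dienone whose C4 (future C1') is prochiral.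

Step 4
Reactants: 7 4-{4,6-bis[2-(trimethylsilyl)ethoxy]pyridin-3-yl}-4-(triethylsilyloxy)cyclohexa-2,5-dien-1-one
Product: 8 (1R,5R,6S)-5-{4,6-bis[2-(trimethylsilyl)ethoxy]pyridin-3-yl}-5-(triethylsilyloxy)-7-oxabicyclo[4.1.0]hept-3-en-2-one (oxirane cis to the pyridyl group, trans to the silyloxy group)
Conditions: 9-amino-9-deoxy-epi-quinidine (10 mol%), CF3CO2H (20 mol%), 50% aq. H2O2 (1.1 equiv), dioxane, 30 °C
Reagents that add atoms: hydrogen peroxide, OO
Why: The primary amine condenses with the dienone carbonyl to a cross-conjugated iminium ion, the protonated quinuclidine hydrogen-bonds hydrogen peroxide and delivers it to C2' in a conjugate addition, and the β-hydroperoxy enamine then closes on the proximal oxygen with loss of water to make the C2'–O and C3'–O bonds before hydrolysis frees the catalyst. The closest known reaction type is the Weitz–Scheffer epoxidation of cyclic enones catalysed by cinchona primary amine salts, together with the chiral-cation-mediated epoxidation of quinone monoketals, which are prochiral cyclohexadienones of the same class. The oxirane closes in a 3-exo-tet mode. C2' and C3' are set by the enone face that receives the peroxide, and C1', to which no bond is made, becomes a stereocentre because only one of its two enantiotopic enone arms is oxidised. Two selectivities are needed: attack anti to the C1'–O bond, which the substrate should secure because the silyl ether offers no hydrogen-bond donor and its C–O σ* orbital, dipole and triethylsilyl bulk all favour approach from the pyridyl face; and choice of the arm, which the catalyst should secure because it accepts one β-face only and only one arm presents that face anti to the silyloxy group. One equivalent of oxidant limits bis-epoxidation, and faster over-oxidation of the minor enantiomer should further enrich 8.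

Step 5
Reactants: 8 (1R,5R,6S)-5-{4,6-bis[2-(trimethylsilyl)ethoxy]pyridin-3-yl}-5-(triethylsilyloxy)-7-oxabicyclo[4.1.0]hept-3-en-2-one
Product: 9 (1R,5R,6S)-5-{4,6-bis[2-(trimethylsilyl)ethoxy]pyridin-3-yl}-5-(triethylsilyloxy)-7-oxabicyclo[4.1.0]heptan-2-one
Conditions: [(Ph3P)CuH]6 (0.35 equiv), H2O (3 equiv), toluene, rt
Reagents that add atoms: none
Why: Conjugate reduction with the copper hydride hexamer: hydride adds to C6' of the remaining enone and water protonates the copper enolate at C5', while ketone, oxirane, silyl ethers and pyridine are not reduced and no stereocentre is touched.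

Step 6
Reactants: 9 (1R,5R,6S)-5-{4,6-bis[2-(trimethylsilyl)ethoxy]pyridin-3-yl}-5-(triethylsilyloxy)-7-oxabicyclo[4.1.0]heptan-2-one
Product: 10 (1S,2R,5R,6S)-5-{4,6-bis[2-(trimethylsilyl)ethoxy]pyridin-3-yl}-5-(triethylsilyloxy)-7-oxabicyclo[4.1.0]heptan-2-ol (hydroxyl trans to the oxirane, cis to the silyloxy group)
Conditions: NaBH4, CeCl3·7H2O, MeOH, −78 °C
Reagents that add atoms: none
Why: Luche-type borohydride reduction: in the half-chair of 9 the pyridyl group sits pseudoequatorial and the silyloxy group pseudoaxial on the lower face, so axial hydride delivery to C4' from the oxirane face (helped by cation bridging between the carbonyl and oxirane oxygens) should give the equatorial alcohol trans to the oxirane, which is (R) at C4'.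

Step 7
Reactants: 10 (1S,2R,5R,6S)-5-{4,6-bis[2-(trimethylsilyl)ethoxy]pyridin-3-yl}-5-(triethylsilyloxy)-7-oxabicyclo[4.1.0]heptan-2-ol
Product: 11 5-[(1S,2R,5R,6R)-5-(tert-butyldimethylsilyloxy)-2-(triethylsilyloxy)-7-oxabicyclo[4.1.0]heptan-2-yl]-2,4-bis[2-(trimethylsilyl)ethoxy]pyridine
Conditions: t-BuMe2SiCl, imidazole, DMAP (cat.), DMF, rt
Reagents that add atoms: tert-butyldimethylsilyl chloride, CC(C)(C)[Si](C)(C)Cl
Why: Standard silylation of the secondary alcohol under non-acidic conditions leaves the oxirane and the tertiary silyl ether intact and masks the hydroxyl for the lithiation and oxidation that follow.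

Step 8
Reactants: 12 (S)-citronellal
Product: 13 (6S)-8,8-dimethoxy-2,6-dimethyloct-2-ene
Conditions: HC(OMe)3, MeOH, pyridinium p-toluenesulfonate (cat.), rt
Reagents that add atoms: trimethyl orthoformate, COC(OC)OC; methanol, CO
Why: Acid-catalysed acetalisation driven by the orthoformate masks the aldehyde for the redox and olefination steps, and the mild pyridinium acid avoids the carbonyl-ene cyclisation of citronellal.

Step 9
Reactants: 13 (6S)-8,8-dimethoxy-2,6-dimethyloct-2-ene
Product: 15 (2E,6S)-8,8-dimethoxy-2,6-dimethyloct-2-enal, via allylic alcohol 14 (not isolated)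
Conditions: SeO2 (0.5 equiv), t-BuOOH (in decane), CH2Cl2, 0 °C → rt; then MnO2, CH2Cl2, rt
Reagents that add atoms: tert-butyl hydroperoxide, CC(C)(C)OO; selenium dioxide, O=[Se]=O
Why: Sharpless allylic oxidation (ene reaction then [2,3]-sigmatropic shift) functionalises the (E)-methyl group of the trisubstituted alkene selectively, and MnO2 converges the allylic alcohol and any enal already formed on the (E)-enal.

Step 10
Reactants: 15 (2E,6S)-8,8-dimethoxy-2,6-dimethyloct-2-enal
Product: 16 ethyl (2E,4E,8S)-10,10-dimethoxy-4,8-dimethyldeca-2,4-dienoate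
Conditions: Ph3P=CHCO2Et, toluene, 80 °C
Reagents that add atoms: ethyl (triphenylphosphoranylidene)acetate, CCOC(=O)C=P(c1ccccc1)(c1ccccc1)c1ccccc1
Why: Wittig reaction of the stabilised ylide forms the new C2=C3 alkene with E geometry and the acetal is inert.

Step 11
Reactants: 16 ethyl (2E,4E,8S)-10,10-dimethoxy-4,8-dimethyldeca-2,4-dienoate
Product: 17 (2E,4E,8S)-10,10-dimethoxy-4,8-dimethyldeca-2,4-dien-1-ol
Conditions: i-Bu2AlH, CH2Cl2, −78 °C
Reagents that add atoms: none
Why: 1,2-Reduction of the conjugated ester by the aluminium hydride at low temperature gives the dienyl alcohol without touching diene or acetal, which turns the electron-poor dienoate into a diene fit for a normal-demand cycloaddition.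

Step 12
Reactants: 17 (2E,4E,8S)-10,10-dimethoxy-4,8-dimethyldeca-2,4-dien-1-ol
Product: 18 tert-butyl{[(2E,4E,8S)-10,10-dimethoxy-4,8-dimethyldeca-2,4-dien-1-yl]oxy}diphenylsilane
Conditions: t-BuPh2SiCl, imidazole, CH2Cl2, 0 °C → rt
Reagents that add atoms: tert-butyl(chloro)diphenylsilane, CC(C)(C)[Si](Cl)(c1ccccc1)c1ccccc1
Why: Silylation gives a robust ether that should survive acetal hydrolysis and the Lewis acid of step 15.

Step 13
Reactants: 18 tert-butyl{[(2E,4E,8S)-10,10-dimethoxy-4,8-dimethyldeca-2,4-dien-1-yl]oxy}diphenylsilane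
Product: 19 (3S,6E,8E)-10-[(tert-butyldiphenylsilyl)oxy]-3,7-dimethyldeca-6,8-dienal
Conditions: pyridinium p-toluenesulfonate (cat.), acetone/H2O, 45 °C
Reagents that add atoms: water, O
Why: Mild acid-catalysed acetal hydrolysis unmasks the aldehyde, and the tert-butyldiphenylsilyl ether is stable to the pyridinium acid.

Step 14
Reactants: 19 (3S,6E,8E)-10-[(tert-butyldiphenylsilyl)oxy]-3,7-dimethyldeca-6,8-dienal
Product: 20 (2E,5S,8E,10E)-12-[(tert-butyldiphenylsilyl)oxy]-5,9-dimethyldodeca-2,8,10-trienal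
Conditions: Ph3P=CHCHO, toluene, 80 °C
Reagents that add atoms: (triphenylphosphoranylidene)acetaldehyde, O=CC=P(c1ccccc1)(c1ccccc1)c1ccccc1
Why: Wittig reaction with the formyl-stabilised ylide homologates the saturated aldehyde to the (E)-enal that serves as dienophile.

Step 15
Reactants: 20 (2E,5S,8E,10E)-12-[(tert-butyldiphenylsilyl)oxy]-5,9-dimethyldodeca-2,8,10-trienal
Product: 21 (1R,2S,4aS,7S,8aS)-2-{[(tert-butyldiphenylsilyl)oxy]methyl}-4,7-dimethyl-1,2,4a,5,6,7,8,8a-octahydronaphthalene-1-carbaldehyde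
Conditions: Me2AlCl (1.1 equiv), CH2Cl2, −78 → −30 °C
Reagents that add atoms: none
Why: Lewis acid promoted type 1 intramolecular Diels–Alder reaction of an (E,E,E)-2,8,10-trienal: the aluminium-bound enal should react through the endo transition state with a chair-like tether that keeps the C5 methyl equatorial, giving the trans-fused decalin and setting C1, C4a and C8a relative to the citronellal-derived C7, while the E,E-diene places the silyloxymethyl group at C2 cis to the formyl group (corrected in step 18).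

Step 16
Reactants: 21 (1R,2S,4aS,7S,8aS)-2-{[(tert-butyldiphenylsilyl)oxy]methyl}-4,7-dimethyl-1,2,4a,5,6,7,8,8a-octahydronaphthalene-1-carbaldehyde
Product: 22 tert-butyl{[(1R,2R,4aS,7S,8aR)-4,7-dimethyl-1-[(E)-prop-1-en-1-yl]-1,2,4a,5,6,7,8,8a-octahydronaphthalen-2-yl]methoxy}diphenylsilane
Conditions: 5-(ethylsulfonyl)-1-phenyl-1H-tetrazole, KN(SiMe3)2, DME, −60 °C → rt
Reagents that add atoms: 5-(ethylsulfonyl)-1-phenyl-1H-tetrazole, CCS(=O)(=O)c1nnnn1-c1ccccc1
Why: Julia–Kocienski olefination: the potassium anion of the phenyltetrazolyl sulfone adds to the α-branched aldehyde and Smiles rearrangement with loss of SO2 and tetrazololate should give the (E)-propenyl group, C1 being already in its stable equatorial configuration.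

Step 17
Reactants: 22 tert-butyl{[(1R,2R,4aS,7S,8aR)-4,7-dimethyl-1-[(E)-prop-1-en-1-yl]-1,2,4a,5,6,7,8,8a-octahydronaphthalen-2-yl]methoxy}diphenylsilane
Product: 23 [(1R,2R,4aS,7S,8aR)-4,7-dimethyl-1-[(E)-prop-1-en-1-yl]-1,2,4a,5,6,7,8,8a-octahydronaphthalen-2-yl]methanol
Conditions: Bu4NF, THF, rt
Reagents that add atoms: none
Why: Fluoride cleaves the primary silyl ether and nothing else in the molecule is fluoride-sensitive.

Step 18
Reactants: 23 [(1R,2R,4aS,7S,8aR)-4,7-dimethyl-1-[(E)-prop-1-en-1-yl]-1,2,4a,5,6,7,8,8a-octahydronaphthalen-2-yl]methanol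
Product: 25 (1R,2S,4aS,7S,8aR)-4,7-dimethyl-1-[(E)-prop-1-en-1-yl]-1,2,4a,5,6,7,8,8a-octahydronaphthalene-2-carbaldehyde, via cis-aldehyde 24 (not isolated)
Conditions: Dess–Martin periodinane, pyridine, CH2Cl2, 0 °C → rt; then DBU (0.3 equiv), CH2Cl2, rt
Reagents that add atoms: none
Why: Dess–Martin oxidation gives the cis aldehyde 24, and catalytic DBU equilibrates the α-centre through the dienolate with kinetic α-reprotonation, so the formyl group should settle pseudoequatorial and trans to the propenyl group (2S) before conjugation of the β,γ-alkene sets in.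

Step 19
Reactants: 11 5-[(1S,2R,5R,6R)-5-(tert-butyldimethylsilyloxy)-2-(triethylsilyloxy)-7-oxabicyclo[4.1.0]heptan-2-yl]-2,4-bis[2-(trimethylsilyl)ethoxy]pyridine, 25 (1R,2S,4aS,7S,8aR)-4,7-dimethyl-1-[(E)-prop-1-en-1-yl]-1,2,4a,5,6,7,8,8a-octahydronaphthalene-2-carbaldehyde
Product: 27 {2,4-bis[2-(trimethylsilyl)ethoxy]-5-[(1S,2R,5R,6R)-5-(tert-butyldimethylsilyloxy)-2-(triethylsilyloxy)-7-oxabicyclo[4.1.0]heptan-2-yl]pyridin-3-yl}[(1R,2S,4aS,7S,8aR)-4,7-dimethyl-1-[(E)-prop-1-en-1-yl]-1,2,4a,5,6,7,8,8a-octahydronaphthalen-2-yl]methanol (both carbinol epimers), via 3-lithiopyridine 26 (not isolated)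
Conditions: t-BuLi (1.05 equiv), THF, −78 °C; then 25, −78 → −40 °C
Reagents that add atoms: none
Why: Directed ortho-metalation: C3–H lies between two alkoxy groups and should be removed at −78 °C far faster than the alkyllithium attacks the oxirane or silyl ethers, and the aryllithium then adds to the aldehyde as in related additions of 3-lithio-2,4-dialkoxypyridines; the new carbinol centre is inconsequential because step 20 oxidises it.

Step 20
Reactants: 27 the carbinol of step 19
Product: 28 {2,4-bis[2-(trimethylsilyl)ethoxy]-5-[(1S,2R,5R,6R)-5-(tert-butyldimethylsilyloxy)-2-(triethylsilyloxy)-7-oxabicyclo[4.1.0]heptan-2-yl]pyridin-3-yl}[(1R,2S,4aS,7S,8aR)-4,7-dimethyl-1-[(E)-prop-1-en-1-yl]-1,2,4a,5,6,7,8,8a-octahydronaphthalen-2-yl]methanone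
Conditions: Dess–Martin periodinane, pyridine, CH2Cl2, 0 °C → rt
Reagents that add atoms: none
Why: Dess–Martin oxidation of both carbinol epimers converges on one ketone, and pyridine buffering protects the oxirane and silyl ethers.

Step 21
Reactants: 28 the ketone of step 20
Product: 29 3-[(1R,2S,4aS,7S,8aR)-4,7-dimethyl-1-[(E)-prop-1-en-1-yl]-1,2,4a,5,6,7,8,8a-octahydronaphthalene-2-carbonyl]-5-[(1S,2R,5R,6S)-2,5-dihydroxy-7-oxabicyclo[4.1.0]heptan-2-yl]-4-hydroxypyridin-2(1H)-one (CNP0494338.1)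
Conditions: Bu4NF (excess), AcOH, THF, 0 → 40 °C; pH 5 buffer work-up
Reagents that add atoms: none
Why: Fluoride attacks silicon in each 2-(trimethylsilyl)ethyl ether and triggers β-fragmentation to ethene and Me3SiF with a lactam anion and a vinylogous acid anion as leaving groups, the same reagent cleaves the triethylsilyl and tert-butyldimethylsilyl ethers, and acetic acid buffering keeps alkoxide basicity low so that Payne rearrangement of the oxirane and disturbance of the ketone α-centre (already in its stable configuration) should be avoided.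

**Compound list**

1 | 5-bromo-2,4-dichloropyridine | Clc1cc(Cl)c(Br)cn1 | starting material
2 | 5-bromo-2,4-bis[2-(trimethylsilyl)ethoxy]pyridine | C[Si](C)(C)CCOc1cc(OCC[Si](C)(C)C)c(Br)cn1 | intermediate
3 | 4,4-dimethoxycyclohexa-2,5-dien-1-one | COC1(OC)C=CC(=O)C=C1 | starting material
4 | {4,6-bis[2-(trimethylsilyl)ethoxy]pyridin-3-yl}lithium | C[Si](C)(C)CCOc1cc(OCC[Si](C)(C)C)c([Li])cn1 | intermediate
5 | lithium 1-{4,6-bis[2-(trimethylsilyl)ethoxy]pyridin-3-yl}-4,4-dimethoxycyclohexa-2,5-dien-1-olate | C[Si](C)(C)CCOc1cc(OCC[Si](C)(C)C)c(cn1)C1(O[Li])C=CC(OC)(OC)C=C1 | intermediate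
6 | 5-[4,4-dimethoxy-1-(triethylsilyloxy)cyclohexa-2,5-dien-1-yl]-2,4-bis[2-(trimethylsilyl)ethoxy]pyridine | C[Si](C)(C)CCOc1cc(OCC[Si](C)(C)C)c(cn1)C1(O[Si](CC)(CC)CC)C=CC(OC)(OC)C=C1 | intermediate
7 | 4-{4,6-bis[2-(trimethylsilyl)ethoxy]pyridin-3-yl}-4-(triethylsilyloxy)cyclohexa-2,5-dien-1-one | C[Si](C)(C)CCOc1cc(OCC[Si](C)(C)C)c(cn1)C1(O[Si](CC)(CC)CC)C=CC(=O)C=C1 | intermediate
8 | (1R,5R,6S)-5-{4,6-bis[2-(trimethylsilyl)ethoxy]pyridin-3-yl}-5-(triethylsilyloxy)-7-oxabicyclo[4.1.0]hept-3-en-2-one | C[Si](C)(C)CCOc1cc(OCC[Si](C)(C)C)c(cn1)[C@]1(O[Si](CC)(CC)CC)C=CC(=O)[C@@H]2O[C@@H]21 | intermediate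
9 | (1R,5R,6S)-5-{4,6-bis[2-(trimethylsilyl)ethoxy]pyridin-3-yl}-5-(triethylsilyloxy)-7-oxabicyclo[4.1.0]heptan-2-one | C[Si](C)(C)CCOc1cc(OCC[Si](C)(C)C)c(cn1)[C@]1(O[Si](CC)(CC)CC)CCC(=O)[C@@H]2O[C@@H]21 | intermediate
10 | (1S,2R,5R,6S)-5-{4,6-bis[2-(trimethylsilyl)ethoxy]pyridin-3-yl}-5-(triethylsilyloxy)-7-oxabicyclo[4.1.0]heptan-2-ol | C[Si](C)(C)CCOc1cc(OCC[Si](C)(C)C)c(cn1)[C@]1(O[Si](CC)(CC)CC)CC[C@@H](O)[C@@H]2O[C@@H]21 | intermediate
11 | 5-[(1S,2R,5R,6R)-5-(tert-butyldimethylsilyloxy)-2-(triethylsilyloxy)-7-oxabicyclo[4.1.0]heptan-2-yl]-2,4-bis[2-(trimethylsilyl)ethoxy]pyridine | C[Si](C)(C)CCOc1cc(OCC[Si](C)(C)C)c(cn1)[C@]1(O[Si](CC)(CC)CC)CC[C@@H](O[Si](C)(C)C(C)(C)C)[C@@H]2O[C@@H]21 | intermediate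
12 | (S)-citronellal, (3S)-3,7-dimethyloct-6-enal | C[C@@H](CCC=C(C)C)CC=O | starting material
13 | (6S)-8,8-dimethoxy-2,6-dimethyloct-2-ene | COC(OC)C[C@@H](C)CCC=C(C)C | intermediate
14 | (2E,6S)-8,8-dimethoxy-2,6-dimethyloct-2-en-1-ol | COC(OC)C[C@@H](C)CC/C=C(\C)CO | intermediate
15 | (2E,6S)-8,8-dimethoxy-2,6-dimethyloct-2-enal | COC(OC)C[C@@H](C)CC/C=C(\C)C=O | intermediate
16 | ethyl (2E,4E,8S)-10,10-dimethoxy-4,8-dimethyldeca-2,4-dienoate | COC(OC)C[C@@H](C)CC/C=C(\C)/C=C/C(=O)OCC | intermediate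
17 | (2E,4E,8S)-10,10-dimethoxy-4,8-dimethyldeca-2,4-dien-1-ol | COC(OC)C[C@@H](C)CC/C=C(\C)/C=C/CO | intermediate
18 | tert-butyl{[(2E,4E,8S)-10,10-dimethoxy-4,8-dimethyldeca-2,4-dien-1-yl]oxy}diphenylsilane | COC(OC)C[C@@H](C)CC/C=C(\C)/C=C/CO[Si](c1ccccc1)(c1ccccc1)C(C)(C)C | intermediate
19 | (3S,6E,8E)-10-[(tert-butyldiphenylsilyl)oxy]-3,7-dimethyldeca-6,8-dienal | O=CC[C@@H](C)CC/C=C(\C)/C=C/CO[Si](c1ccccc1)(c1ccccc1)C(C)(C)C | intermediate
20 | (2E,5S,8E,10E)-12-[(tert-butyldiphenylsilyl)oxy]-5,9-dimethyldodeca-2,8,10-trienal | O=C/C=C/C[C@@H](C)CC/C=C(\C)/C=C/CO[Si](c1ccccc1)(c1ccccc1)C(C)(C)C | intermediate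
21 | (1R,2S,4aS,7S,8aS)-2-{[(tert-butyldiphenylsilyl)oxy]methyl}-4,7-dimethyl-1,2,4a,5,6,7,8,8a-octahydronaphthalene-1-carbaldehyde | O=C[C@@H]1[C@H]2C[C@@H](C)CC[C@@H]2C(C)=C[C@@H]1CO[Si](c1ccccc1)(c1ccccc1)C(C)(C)C | intermediate
22 | tert-butyl{[(1R,2R,4aS,7S,8aR)-4,7-dimethyl-1-[(E)-prop-1-en-1-yl]-1,2,4a,5,6,7,8,8a-octahydronaphthalen-2-yl]methoxy}diphenylsilane | C/C=C/[C@@H]1[C@H]2C[C@@H](C)CC[C@@H]2C(C)=C[C@@H]1CO[Si](c1ccccc1)(c1ccccc1)C(C)(C)C | intermediate
23 | [(1R,2R,4aS,7S,8aR)-4,7-dimethyl-1-[(E)-prop-1-en-1-yl]-1,2,4a,5,6,7,8,8a-octahydronaphthalen-2-yl]methanol | C/C=C/[C@@H]1[C@H]2C[C@@H](C)CC[C@@H]2C(C)=C[C@@H]1CO | intermediate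
24 | (1R,2R,4aS,7S,8aR)-4,7-dimethyl-1-[(E)-prop-1-en-1-yl]-1,2,4a,5,6,7,8,8a-octahydronaphthalene-2-carbaldehyde (formyl cis to propenyl) | C/C=C/[C@@H]1[C@H]2C[C@@H](C)CC[C@@H]2C(C)=C[C@@H]1C=O | intermediate
25 | (1R,2S,4aS,7S,8aR)-4,7-dimethyl-1-[(E)-prop-1-en-1-yl]-1,2,4a,5,6,7,8,8a-octahydronaphthalene-2-carbaldehyde (formyl trans to propenyl) | C/C=C/[C@@H]1[C@H]2C[C@@H](C)CC[C@@H]2C(C)=C[C@H]1C=O | intermediate
26 | {2,4-bis[2-(trimethylsilyl)ethoxy]-5-[(1S,2R,5R,6R)-5-(tert-butyldimethylsilyloxy)-2-(triethylsilyloxy)-7-oxabicyclo[4.1.0]heptan-2-yl]pyridin-3-yl}lithium | C[Si](C)(C)CCOc1c([Li])c(OCC[Si](C)(C)C)c(cn1)[C@]1(O[Si](CC)(CC)CC)CC[C@@H](O[Si](C)(C)C(C)(C)C)[C@@H]2O[C@@H]21 | intermediate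
27 | {2,4-bis[2-(trimethylsilyl)ethoxy]-5-[(1S,2R,5R,6R)-5-(tert-butyldimethylsilyloxy)-2-(triethylsilyloxy)-7-oxabicyclo[4.1.0]heptan-2-yl]pyridin-3-yl}[(1R,2S,4aS,7S,8aR)-4,7-dimethyl-1-[(E)-prop-1-en-1-yl]-1,2,4a,5,6,7,8,8a-octahydronaphthalen-2-yl]methanol, both carbinol epimers | C/C=C/[C@@H]1[C@H]2C[C@@H](C)CC[C@@H]2C(C)=C[C@H]1C(O)c1c(OCC[Si](C)(C)C)c(cnc1OCC[Si](C)(C)C)[C@]1(O[Si](CC)(CC)CC)CC[C@@H](O[Si](C)(C)C(C)(C)C)[C@@H]2O[C@@H]21 | intermediate
28 | {2,4-bis[2-(trimethylsilyl)ethoxy]-5-[(1S,2R,5R,6R)-5-(tert-butyldimethylsilyloxy)-2-(triethylsilyloxy)-7-oxabicyclo[4.1.0]heptan-2-yl]pyridin-3-yl}[(1R,2S,4aS,7S,8aR)-4,7-dimethyl-1-[(E)-prop-1-en-1-yl]-1,2,4a,5,6,7,8,8a-octahydronaphthalen-2-yl]methanone | C/C=C/[C@@H]1[C@H]2C[C@@H](C)CC[C@@H]2C(C)=C[C@H]1C(=O)c1c(OCC[Si](C)(C)C)c(cnc1OCC[Si](C)(C)C)[C@]1(O[Si](CC)(CC)CC)CC[C@@H](O[Si](C)(C)C(C)(C)C)[C@@H]2O[C@@H]21 | intermediate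
29 | 3-[(1R,2S,4aS,7S,8aR)-4,7-dimethyl-1-[(E)-prop-1-en-1-yl]-1,2,4a,5,6,7,8,8a-octahydronaphthalene-2-carbonyl]-5-[(1S,2R,5R,6S)-2,5-dihydroxy-7-oxabicyclo[4.1.0]heptan-2-yl]-4-hydroxypyridin-2(1H)-one | C/C=C/[C@@H]1[C@H]2C[C@@H](C)CC[C@@H]2C(C)=C[C@H]1C(=O)c1c(O)c([C@]2(O)CC[C@@H](O)[C@@H]3O[C@@H]32)c[nH]c1=O | target

**Step count**

Total: 21 steps. Longest linear sequence: 14 steps (steps 8–21, from (S)-citronellal); the pyridine branch is 10 steps (steps 1–7 and 19–21).

**Steps most likely to fail**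

Step 4. The peroxide may be delivered on the silyloxy face of the dienone (poor facial selectivity), or the catalyst may discriminate weakly between the two enone arms, so that the epoxide forms as the wrong diastereomer or with low enantiomeric purity. The fallback sets out from 7 and comes back at 8, and it fixes the face with a directing group instead of relying on the silyl ether. Luche reduction of 7 (NaBH4, CeCl3·7H2O, MeOH, −78 °C) should give the achiral cis-4-pyridyl-4-(triethylsilyloxy)cyclohexa-2,5-dien-1-ol F1, with the hydroxyl cis to the pyridyl group; the trans isomer would be separated and re-oxidised to 7 with MnO2. A hydroxyl-directed desymmetrising epoxidation (VO(Oi-Pr)3, chiral C2-symmetric bis-hydroxamic acid ligand, t-BuOOH, toluene, 0 °C) then transfers oxygen within the vanadate ester to the face that carries the hydroxyl and the pyridyl group, with the ligand choosing the arm, to give the epoxy cyclohexenol F2. Oxidation of the allylic alcohol of F2 with Dess–Martin periodinane returns 8.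

Step 6. Hydride may enter C4' from the lower face, anti to the oxirane, which would give the C4' epimer (hydroxyl cis to the oxirane). The fallback sets out from 9 and comes back at 10, and it sets C4' by an invertive displacement. Reduction of 9 with the bulky Li(s-Bu)3BH (THF, −78 °C), which is forced to approach anti to the oxirane oxygen, should give the cis-epoxy alcohol F3. Mitsunobu reaction (4-nitrobenzoic acid, PPh3, diisopropyl azodicarboxylate, toluene, 0 °C → rt) inverts C4' to the 4-nitrobenzoate F4. Brief methanolysis (K2CO3, MeOH, 0 °C) gives 10.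

Step 19. Deprotonation at C3 may be slow or unselective, so that the alkyllithium base opens the oxirane or attacks a silyl ether before C3–H is removed. The fallback sets out from 11 and comes back at 27 by way of 26, and it generates the nucleophile by halogen–metal exchange instead of deprotonation. Electrophilic iodination of 11 (N-iodosuccinimide, MeCN, rt → 40 °C) at the only free position flanked by both alkoxy groups should give the 3-iodopyridine F5. Iodine–lithium exchange (n-BuLi, THF/Et2O, −100 °C) is complete within minutes at a temperature where the oxirane is inert and delivers 26, which is combined with 25 as in step 19 to give 27.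

**Further compounds**

F1 | step 4 | cis-4-{4,6-bis[2-(trimethylsilyl)ethoxy]pyridin-3-yl}-4-(triethylsilyloxy)cyclohexa-2,5-dien-1-ol (hydroxyl cis to the pyridyl group) | O[C@H]1C=C[C@](c2cnc(OCC[Si](C)(C)C)cc2OCC[Si](C)(C)C)(O[Si](CC)(CC)CC)C=C1
F2 | step 4 | (1S,2S,5R,6S)-5-{4,6-bis[2-(trimethylsilyl)ethoxy]pyridin-3-yl}-5-(triethylsilyloxy)-7-oxabicyclo[4.1.0]hept-3-en-2-ol | C[Si](C)(C)CCOc1cc(OCC[Si](C)(C)C)c(cn1)[C@]1(O[Si](CC)(CC)CC)C=C[C@H](O)[C@@H]2O[C@@H]21
F3 | step 6 | (1S,2S,5R,6S)-5-{4,6-bis[2-(trimethylsilyl)ethoxy]pyridin-3-yl}-5-(triethylsilyloxy)-7-oxabicyclo[4.1.0]heptan-2-ol (hydroxyl cis to the oxirane) | C[Si](C)(C)CCOc1cc(OCC[Si](C)(C)C)c(cn1)[C@]1(O[Si](CC)(CC)CC)CC[C@H](O)[C@@H]2O[C@@H]21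
F4 | step 6 | (1S,2R,5R,6S)-5-{4,6-bis[2-(trimethylsilyl)ethoxy]pyridin-3-yl}-5-(triethylsilyloxy)-7-oxabicyclo[4.1.0]heptan-2-yl 4-nitrobenzoate | C[Si](C)(C)CCOc1cc(OCC[Si](C)(C)C)c(cn1)[C@]1(O[Si](CC)(CC)CC)CC[C@@H](OC(=O)c2ccc(cc2)[N+](=O)[O-])[C@@H]2O[C@@H]21
F5 | step 19 | 5-[(1S,2R,5R,6R)-5-(tert-butyldimethylsilyloxy)-2-(triethylsilyloxy)-7-oxabicyclo[4.1.0]heptan-2-yl]-3-iodo-2,4-bis[2-(trimethylsilyl)ethoxy]pyridine | C[Si](C)(C)CCOc1c(I)c(OCC[Si](C)(C)C)c(cn1)[C@]1(O[Si](CC)(CC)CC)CC[C@@H](O[Si](C)(C)C(C)(C)C)[C@@H]2O[C@@H]21
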